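**Plan**
The retrosynthesis first trades the two C2–Br bonds for C2–SiMe3 bonds, then cuts C3–C3a and N1–C2 in each indole half, four skeletal bonds in all.
The feature that allows this is the unbranched four-carbon chain C2–C3–C3'–C2' joining the two pyrrole rings and ending in bromine at both ends. It is a buta-1,3-diyne in disguise, with silicon standing in for bromine.
Forward: 3,4-dibromoaniline is iodinated ortho to nitrogen. One palladium-catalysed operation then closes the first pyrrole ring on one triple bond of the diyne and the second pyrrole ring on the other. Twofold ipso-bromodesilylation finishes the route.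
Both benzene rings are bought with their bromines in place; the 3,3' bond is never formed, it is the central single bond of the diyne.
There is no stereocentre, so no stereochemistry has to be set.

Key step: step 2

Remark: the 3,3' axis of the target is written without a descriptor, so the compound is treated as stereochemically undefined; both N–H groups stay free throughout because neither the annulation nor the final bromination needs protection.

**Step 1**
Reactants: 1 3,4-dibromoaniline
Product: 2 4,5-dibromo-2-iodoaniline
Conditions: NIS (1.05 equiv), AcOH, rt, dark
Reagents that add atoms: N-iodosuccinimide, O=C1CCC(=O)N1I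
Why: Electrophilic aromatic iodination directed by the amino group: the para position is blocked by bromine and, of the two ortho positions, C6 is open while C2 is wedged between NH2 and Br, so iodine should enter at C6.

**Step 2**
Reactants: 2 4,5-dibromo-2-iodoaniline (two molecules per diyne, 2.3 equiv in all); 3 1,4-bis(trimethylsilyl)buta-1,3-diyne
Product: 5 5,5',6,6'-tetrabromo-2,2'-bis(trimethylsilyl)-1H,1'H-3,3'-biindole, via 3-alkynyl-2-silylindole 4 (not isolated)
Conditions: Pd(OAc)2 (10 mol %), LiCl (2 equiv), Na2CO3 (5 equiv), DMF, 100 °C, argon
Reagents that add atoms: none
Why: Proposed new method: zerovalent palladium formed from Pd(OAc)2 should insert into the C–I bond of 2, the arylpalladium should add syn across one triple bond of 3 so that the aryl carbon bonds to the inner alkyne carbon (C3–C3a) and palladium sits on the silicon-bearing carbon, and binding of the amine, loss of HI to the carbonate and C–N reductive elimination should then form N1–C2 and release 4, whose remaining silylalkyne enters the same cycle with a second molecule of 2. The closest known reaction type is the Larock indole synthesis of 2-silylindoles from 2-iodoanilines and internal silylalkynes; what lacks precedent is its twofold use on a conjugated 1,4-disilylbuta-1,3-diyne, so that the diyne single bond ends as the 3,3' bond of a biindole. Both pyrrole rings close in the same mode, a [3+2] heteroannulation completed by reductive elimination from a six-membered azapalladacycle, the first on the diyne and the second on the alkyne of 4. No stereocentre arises. The step needs regioselectivity in both insertions (silicon at C2 and C2', not at C3) and chemoselectivity for C–I over the C–Br bonds: the first should follow from the preference of the bulky SiMe3 group for the carbon bound to palladium, where the long C–Pd bond relieves strain and silicon stabilises the adjacent C–Pd bond, the second from the much faster oxidative addition of aryl iodides to phosphine-free palladium, supported by the slight excess of 2 that keeps a C–I bond on offer until the diyne is consumed. Na2CO3 is chosen over stronger bases so that the alkynyl C–Si bonds of 3 and 4 are not cleaved before they have directed the insertion.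

**Step 3**
Reactants: 5 5,5',6,6'-tetrabromo-2,2'-bis(trimethylsilyl)-1H,1'H-3,3'-biindole
Product: 6 2,2',5,5',6,6'-hexabromo-1H,1'H-3,3'-biindole (CNP0143195.0)
Conditions: NBS (2.1 equiv), dry CH2Cl2/THF, 0 °C, dark
Reagents that add atoms: N-bromosuccinimide, O=C1CCC(=O)N1Br
Why: Electrophilic ipso-bromodesilylation, a known reaction of 2-silylindoles: bromine from NBS should attack the silicon-bearing C2 of each half, the cation at C3 (benzylic and beta to silicon) should lose SiMe3 to succinimide, and since C3 is substituted and each benzo ring carries two deactivating bromines no other position should compete, while any C2–H arising from stray protodesilylation is brominated by the same reagent to the same product.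

**Compound list**
1 | 3,4-dibromoaniline | Nc1ccc(Br)c(Br)c1 | starting material
2 | 4,5-dibromo-2-iodoaniline | Nc1cc(Br)c(Br)cc1I | intermediate
3 | 1,4-bis(trimethylsilyl)buta-1,3-diyne | C[Si](C)(C)C#CC#C[Si](C)(C)C | starting material
4 | 5,6-dibromo-2-(trimethylsilyl)-3-[(trimethylsilyl)ethynyl]-1H-indole | C[Si](C)(C)C#Cc1c([Si](C)(C)C)[nH]c2cc(Br)c(Br)cc12 | intermediate
5 | 5,5',6,6'-tetrabromo-2,2'-bis(trimethylsilyl)-1H,1'H-3,3'-biindole | C[Si](C)(C)c1[nH]c2cc(Br)c(Br)cc2c1-c1c([Si](C)(C)C)[nH]c2cc(Br)c(Br)cc12 | intermediate
6 | 2,2',5,5',6,6'-hexabromo-1H,1'H-3,3'-biindole | Brc1cc2[nH]c(Br)c(-c3c(Br)[nH]c4cc(Br)c(Br)cc34)c2cc1Br | target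

Total step count: 3
Longest linear sequence: 3 steps (1 → 2 → 5 → 6); the diyne 3 is purchased.

**Steps most likely to fail**

1. Step 2 (the proposed new method).
   - What may go wrong: the diyne may insert with the opposite orientation, with palladium on the inner carbon where the neighbouring triple bond can stabilise it. The carbonate may cleave the alkynyl silyl groups before annulation. The sequence may stall after the first ring because the second insertion is crowded. Palladium may also add slowly into C–Br bonds once iodide runs short.
   - Fallback, using known reaction types only, setting out from 2 and coming back at 6: Sonogashira coupling of 2 with ethynyltrimethylsilane at the C–I bond (PdCl2(PPh3)2, CuI, Et3N, rt) should give 4,5-dibromo-2-[(trimethylsilyl)ethynyl]aniline F1. Bu4NF in hot THF should remove silicon and close the ring by 5-endo-dig amination to 5,6-dibromo-1H-indole F2. Oxidative C3–H/C3–H homocoupling of the free indole under divalent palladium (Pd(O2CCF3)2, AgNO3, DMSO) should give 5,5',6,6'-tetrabromo-1H,1'H-3,3'-biindole F3. Electrophilic bromination of both free C2 positions with NBS, the usual outcome for 3-substituted indoles, then gives 6. Here the 3,3' bond is made by C–H coupling instead of being carried in by the diyne.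

2. Step 3.
   - What may go wrong: NBS may attack C3 or nitrogen, and the resulting bromoindolenine may hydrolyse to oxindoles. Substitution at the second, crowded C–Si bond may remain incomplete.
   - Fallback, setting out from 5 and coming back at 6: the single ipso substitution is divided into protodesilylation and C–H bromination. Bu4NF in warm THF should cleave both C2–Si bonds to give 5,5',6,6'-tetrabromo-1H,1'H-3,3'-biindole F4 (the same substance as F3). Pyridinium tribromide in THF/pyridine at 0 °C should then brominate C2 and C2' by ordinary electrophilic substitution to give 6, without a silyl leaving group and with a milder bromine source.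

3. Step 1.
   - What may go wrong: iodine may enter at the crowded C2 position, iodination may occur twice, or the electron-rich aniline may be oxidised.
   - Fallback, setting out from 1 and coming back at 2: acetylation with Ac2O should give N-(3,4-dibromophenyl)acetamide F5. Amide-directed ortho C–H iodination through a six-membered palladacycle (Pd(OAc)2, NIS, TsOH, toluene) should give N-(4,5-dibromo-2-iodophenyl)acetamide F6, since palladation is only feasible at the unhindered ortho C–H. Acid hydrolysis (aqueous HCl, dioxane, reflux) then returns 2. Regiochemistry is set by chelation instead of by the innate preference of the ring.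

**Further compounds**
F1 | step 2 | 4,5-dibromo-2-[(trimethylsilyl)ethynyl]aniline | Nc1cc(Br)c(Br)cc1C#C[Si](C)(C)C
F2 | step 2 | 5,6-dibromo-1H-indole | Brc1cc2cc[nH]c2cc1Br
F3 | step 2 | 5,5',6,6'-tetrabromo-1H,1'H-3,3'-biindole | Brc1cc2[nH]cc(-c3c[nH]c4cc(Br)c(Br)cc34)c2cc1Br
F4 | step 3 | 5,5',6,6'-tetrabromo-1H,1'H-3,3'-biindole | Brc1cc2[nH]cc(-c3c[nH]c4cc(Br)c(Br)cc34)c2cc1Br
F5 | step 1 | N-(3,4-dibromophenyl)acetamide | CC(=O)Nc1ccc(Br)c(Br)c1
F6 | step 1 | N-(4,5-dibromo-2-iodophenyl)acetamide | CC(=O)Nc1cc(Br)c(Br)cc1I
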